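## Analysis of the target

Compound 28 is a 4→6-linked biflavonoid in which each half is a chromane (ring A fused to the pyran ring C) carrying an aryl ring B on C2. The upper half is a 3',4',7,8-tetrahydroxyflavan-3-ol whose C4 is bonded to C6 of ring A of the lower half, a 4',7,8-trihydroxyflavan-3,4-diol. There are six stereocentres: in the upper unit the C2 aryl group and C3–OH are cis and the C4–aryl bond is trans to both (2R,3R,4S), whereas in the lower unit the C2 aryl group, C3–OH and C4–OH all lie on one face of ring C (2R,3R,4R). The molecule carries seven phenols, six of them in three catechol pairs that oxidise in air above neutral pH. The lower C4–OH is benzylic and activated by O1 (ortho) and O7 (para), so acid ionises it and epimerises or condenses it, and the interflavan bond is acid-labile as well. The 7,8-dioxygenated ring A is only a moderate nucleophile, so the interflavan bond is harder to make than in the phloroglucinol series. The all-cis triad of the lower ring C is not reached by the usual additions to a flav-3-ene, which come from the face opposite ring B, or by opening an epoxide, which gives a trans diol. The strategy rests on the lower C3–O and C4–O bonds, cis to each other and to ring B: both oxygens are put onto the aryl-bearing face of the C3=C4 bond of a 2H-chromene in one enzymatic event.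

## Retrosynthetic reasoning

**Unmasking (28 ⇐ 27 ⇐ 26).** The seven phenols are carried as benzyl ethers, which leave with hydrogen and need neither acid nor oxidant. The lower cis-diol is carried as an acetonide, which stops O4 from acting as a nucleophile and C4 from ionising during the coupling. The acetonide is removed first so that the last step needs only filtration.

**Interflavan bond (26 ⇒ 14 + 25).** The C4(upper)–C6(lower) bond is cut because it is the only bond between the halves. Cutting it gives two flavans of equal size that share one ring-A building block. In the forward direction a C4 cation from thioether 25 must alkylate C6 of 14 and not C5, and must be attacked trans to the upper C3–OH. C6 is ortho to O7 and para to O1; C5 has one activating oxygen and sits next to the acetonide.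

**Protection of the lower unit (14 ⇐ 13 ⇐ 12).** No skeletal bond is made. Phenols are benzylated before the diol is ketalised, so that acid never meets the free 7-hydroxy compound.

**Key disconnection (12 ⇒ 11).** C3–O and C4–O are cut together. This reduces the three stereocentres of ring C to one (C2) and gives a flat, short precursor. The forward step must add two oxygens suprafacially to C3=C4 on the face that bears ring B, without a cation at C4, and must leave both phenolic arenes alone. A Rieske dioxygenase is chosen because its pocket, not the substrate, selects the face.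

**Ring C of the lower unit (11 ⇐ 10 ⇒ 9).** After removal of the silyl groups, the C3=C4 bond is cut by a metathesis transform. Two terminal alkenes are easy to install and ring closure does not touch C2.

**C2 stereocentre (9 ⇒ 8 + 7).** The O1–C2 bond is cut; an iridium-catalysed allylic etherification of the lithium aryloxide 8 with carbonate 7 forms it and sets C2. The aryloxide 8 is made once from vinylphenol 3 and kept as a stock, because the same nucleophile is needed for both halves. Vinylphenol 3 comes from 1 through 2. The catechol is bridged by a cyclic silylene because an open silyl ether next to the phenoxide would migrate. Carbonate 7 comes from 4 through 5 and 6.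

**Upper electrophile (25 ⇒ 24 ⇒ 23 ⇒ 22).** The upper unit needs C3–O on the aryl face and a C4 substituent trans to it. Bromohydrin 23 (bromine anti to ring B), closure to the syn epoxide 24 and anti opening at C4 give exactly this pattern by known chemistry. The same sequence would give the wrong C4 epimer in the lower unit, which is why the enzymatic step is reserved for 12.

**Upper flavene (22 ⇐ 21 ⇐ 20 ⇒ 19 ⇒ 8 + 18).** The chemistry of the lower half is reused with the shared aryloxide 8. Ring B carries benzyl ethers from the start (18 from 15 through 16 and 17), and the silylene is exchanged for benzyl ethers once ring C is closed.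

## Alternatives that were turned down

**Alternative 1:** Ring C of the upper unit is closed last by cutting its C4–C4a bond; the product is A1, the octabenzyl ether 3,4-acetonide of the target. In the forward step acid ionises a secondary benzylic alcohol on the carbon attached to C6 of the lower ring A, and the free ortho carbon of a tethered 2,3-bis(benzyloxy)phenyl ether closes the six-membered ring by Friedel–Crafts alkylation.
- For: the interflavan carbon is attached to C6 by construction, so there is no regiochemical question and no oligomerisation. An intramolecular closure also suits the weakly nucleophilic ring better than an intermolecular one. On this point it is stronger than the chosen route.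
- Against: it does not address the all-cis lower diol, which must already be present. The complete lower unit is carried through a long linear sequence, and the cation is generated beside its acid-labile benzylic acetonide. The upper C4 is set in a cation cyclisation controlled only by the neighbouring C3 ether.
- Comparison: the chosen strategy solves the all-cis problem directly and keeps the two halves apart until three steps from the end.

**Alternative 2:** Ring C of the lower unit is built by cutting O1–C2 and C3–C4. A chiral Brønsted acid removes one allyloxy group from A3, the diallyl acetal of 3,4-bis(benzyloxy)-2-hydroxybenzaldehyde, and the resulting allyloxy ortho-quinone methide adds A4, (Z)-benzyldimethyl[2-(4-benzyloxyphenyl)vinyl]silane, to give the all-cis flavan A2.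
- For: the ring and all three stereocentres arise in one catalytic step from achiral pieces, with silicon as a masked hydroxyl. In convergence and bond count per step it is stronger than the chosen route, which needs etherification, metathesis and the enzyme.
- Against: the addition can run stepwise through a benzylic cation β to silicon. That cation can lose the silyl group or rotate, which would erase the Z geometry on which the 2,3-cis relation depends. The 3,4-cis relation needs a single endo or exo mode. The benzyloxy group next to the phenol crowds the site where the catalyst binds. After A2, a carbon–silicon oxidation and a deallylation are still required.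
- Comparison: in the chosen strategy the cis relation of the two C–O bonds follows from the mechanism itself, the oxidation level is reached directly, and the key step needs no protecting groups.

**Alternative 3:** Ring C of the lower unit is closed by cutting C4–C4a. An aryl iodide is converted, by cathodically regenerated divalent chromium (CrCl2) with a NiCl2 co-catalyst, into an arylchromium species that adds to an aldehyde tethered through the O1–C2 ether, giving the flavan-4-ol A5.
- For: C2 and C3 come from acyclic stereocontrol, O3 and O4 arrive differentiated, the conditions are neutral, and each reaction type has precedent. On precedent it is stronger than the chosen route.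
- Against: the C4 configuration depends on a contest between chelation by the α-benzyloxy group and a Felkin-type approach inside the forming ring. The α-alkoxy-β-aryloxy aldehyde can epimerise at C3 and lose aryloxide by β-elimination. The hindered O1–C2 ether at an electron-rich benzylic carbon has to be made with defined configuration. The precursor is longer to make than flavene 11.
- Comparison: the chosen strategy sets C3 and C4 together from a precursor reached in nine steps and has no epimerisable aldehyde.

Key step: step 10

**Assumptions.**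
- The (Sa,Sc,Sc) phosphoramidite is assumed to give the (S)-ethers 9 and 19, following the usual facial model of this catalyst family; the mirror-image ligand is used if the opposite sense is found.
- A dioxygenase variant with the required selectivity is assumed to be found by panel screening before scale-up.
- Compounds 4 and 15 are taken as commercial.

## Route

**Step 1**
Reactants: 1 2,3,4-trihydroxybenzaldehyde
Product: 2 2,2-di-tert-butyl-4-hydroxy-1,3,2-benzodioxasilole-5-carbaldehyde
Conditions: t-Bu2Si(OTf)2, 2,6-lutidine, DMF, 0 °C to rt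
Reagents that add atoms: di-tert-butylsilyl bis(trifluoromethanesulfonate) CC(C)(C)[Si](OS(=O)(=O)C(F)(F)F)(OS(=O)(=O)C(F)(F)F)C(C)(C)C
Why: Silylene formation on a catechol; the 2-hydroxyl is held in a hydrogen bond to the formyl group and is the least nucleophilic, so the bridge should form across O3 and O4. A cyclic silylene is used because its silicon cannot reach the neighbouring phenoxide oxygen that is present in steps 2, 6, 7 and 16, which excludes the O-to-O silyl migration that open silyl ethers would undergo.

**Step 2**
Reactants: 2 2,2-di-tert-butyl-4-hydroxy-1,3,2-benzodioxasilole-5-carbaldehyde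
Product: 3 2,2-di-tert-butyl-5-vinyl-1,3,2-benzodioxasilol-4-ol
Conditions: Ph3PCH3Br, NaN(SiMe3)2, THF, 0 °C to rt
Reagents that add atoms: methyltriphenylphosphonium bromide C[P+](c1ccccc1)(c1ccccc1)c1ccccc1.[Br-]
Why: Wittig methylenation of a salicylaldehyde with excess ylide, one equivalent being taken up by the phenol; the hindered silylene is inert to the non-nucleophilic amide base.

**Step 3**
Reactants: 4 methyl (E)-4-hydroxycinnamate
Product: 5 methyl (E)-3-[4-(triisopropylsilyloxy)phenyl]acrylate
Conditions: i-Pr3SiCl, imidazole, DMF, rt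
Reagents that add atoms: chlorotriisopropylsilane CC(C)[Si](Cl)(C(C)C)C(C)C
Why: Standard phenol silylation; the bulky triisopropylsilyl ether resists exchange with the aryloxide used in step 7.

**Step 4**
Reactants: 5 methyl (E)-3-[4-(triisopropylsilyloxy)phenyl]acrylate
Product: 6 (E)-3-[4-(triisopropylsilyloxy)phenyl]prop-2-en-1-ol
Conditions: i-Bu2AlH, CH2Cl2, −78 to 0 °C; aq. KNaC4H4O6
Reagents that add atoms: none
Why: 1,2-Reduction of the cinnamate to the allylic alcohol; the aryl silyl ether is not touched at low temperature.

**Step 5**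
Reactants: 6 (E)-3-[4-(triisopropylsilyloxy)phenyl]prop-2-en-1-ol
Product: 7 (E)-3-[4-(triisopropylsilyloxy)phenyl]allyl methyl carbonate
Conditions: ClCO2Me, pyridine, CH2Cl2, 0 °C
Reagents that add atoms: methyl chloroformate COC(=O)Cl
Why: Acylation of the primary allylic alcohol gives the linear carbonate that serves as allyl donor.

**Step 6**
Reactants: 3 2,2-di-tert-butyl-5-vinyl-1,3,2-benzodioxasilol-4-ol
Product: 8 lithium 2,2-di-tert-butyl-5-vinyl-1,3,2-benzodioxasilol-4-olate
Conditions: LiN(SiMe3)2 (1.0 equiv), THF, 0 °C; volatiles removed under vacuum, solid kept under argon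
Reagents that add atoms: lithium bis(trimethylsilyl)amide [Li+].C[Si](C)(C)[N-][Si](C)(C)C
Why: Acid–base reaction: the silylamide deprotonates the phenol completely and the volatile amine is pumped off, which leaves the amine-free lithium aryloxide. One batch of this salt is prepared and stored so that the same nucleophile serves both etherifications (steps 7 and 16); the cyclic silylene cannot migrate to the neighbouring oxide.

**Step 7**
Reactants: 8 lithium 2,2-di-tert-butyl-5-vinyl-1,3,2-benzodioxasilol-4-olate; 7 (E)-3-[4-(triisopropylsilyloxy)phenyl]allyl methyl carbonate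
Product: 9 (S)-2,2-di-tert-butyl-4-({1-[4-(triisopropylsilyloxy)phenyl]prop-2-en-1-yl}oxy)-5-vinyl-1,3,2-benzodioxasilole
Conditions: [Ir(cod)Cl]2 (2 mol%), (Sa,Sc,Sc)-binaphthol N,N-bis(1-phenylethyl)phosphoramidite (4 mol%, pre-activated with n-PrNH2), THF, rt
Reagents that add atoms: none
Why: Iridium-catalysed enantioselective allylic etherification: the cyclometalated complex formed from [Ir(cod)Cl]2 and the phosphoramidite ionises the linear carbonate and the aryloxide attacks the substituted allyl terminus to give the branched ether. The C2 stereocentre (S) is set by the ligand; the electron-rich carbonate and the ortho,ortho-disubstituted aryloxide lie at the demanding end of this reaction type.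

**Step 8**
Reactants: 9 (S)-2,2-di-tert-butyl-4-({1-[4-(triisopropylsilyloxy)phenyl]prop-2-en-1-yl}oxy)-5-vinyl-1,3,2-benzodioxasilole
Product: 10 (2S)-7,8-(di-tert-butylsilylenedioxy)-2-[4-(triisopropylsilyloxy)phenyl]-2H-chromene
Conditions: second-generation Grubbs catalyst (3 mol%), CH2Cl2 (0.01 M), 40 °C
Reagents that add atoms: none
Why: Ring-closing metathesis of the styrene and the allyl ether terminus closes ring C as the C3=C4 bond with loss of ethene; C2 takes no part.

**Step 9**
Reactants: 10 (2S)-7,8-(di-tert-butylsilylenedioxy)-2-[4-(triisopropylsilyloxy)phenyl]-2H-chromene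
Product: 11 (2S)-2-(4-hydroxyphenyl)-2H-chromene-7,8-diol
Conditions: Bu4NF, AcOH, THF, 0 °C, argon, dark; used at once
Reagents that add atoms: none
Why: Fluoride cleaves both silicon–oxygen groups. Buffering with AcOH keeps the 4'-phenol protonated, so the allylic benzylic C2–O1 bond is not opened through a para-quinone methide, which would racemise C2.

**Step 10**
Reactants: 11 (2S)-2-(4-hydroxyphenyl)-2H-chromene-7,8-diol
Product: 12 (2R,3R,4R)-2-(4-hydroxyphenyl)chromane-3,4,7,8-tetrol
Conditions: resting E. coli cells expressing the selected Rieske dioxygenase (oxygenase, ferredoxin, reductase) and glucose dehydrogenase, D-glucose, air, potassium phosphate buffer pH 6.8, sodium ascorbate, 5% DMSO, 28 °C, dark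
Reagents that add atoms: dioxygen O=O
Why: Proposed new method: in Rieske dioxygenases the [2Fe–2S] cluster passes two electrons from NADH to a mononuclear divalent iron centre that binds O2 side-on and hands both oxygen atoms to one face of a bound alkene, so C3–O and C4–O should form suprafacially in neutral water without a cation at the benzylic C4. The closest known reaction type is the cis-dihydroxylation of 2H-chromene, 1,2-dihydronaphthalene and indene by naphthalene and toluene dioxygenases; a 2-aryl-2H-chromene with free phenols has not been shown as a substrate. No ring is closed. C3 and C4 are the new stereocentres: their cis relation follows from the delivery of one O2 molecule to one face, and their absolute sense (3R,4R, oxygen on the face that carries ring B) is fixed by the orientation in which the protein pocket holds (2S)-11 over the iron, not by the substrate. The step needs face selectivity against the steric bias of the C2 aryl group and chemoselectivity for C3=C4 over arene dioxygenation of rings A and B and over hydroxylation at C2. The substrate helps in that C3=C4 is its only olefin and is conjugated to ring A exactly as in the accepted bicyclic substrates, where the alkene and not the benzene ring is oxidised, and in that ring B can lie pseudo-equatorial near the mean plane of the half-chair and so need not clash with the metal site. The variant that meets both demands is selected from a panel of naphthalene, biphenyl and toluene dioxygenases and their active-site mutants.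

**Step 11**
Reactants: 12 (2R,3R,4R)-2-(4-hydroxyphenyl)chromane-3,4,7,8-tetrol
Product: 13 (2R,3R,4R)-7,8-bis(benzyloxy)-2-[4-(benzyloxy)phenyl]chromane-3,4-diol
Conditions: BnBr, K2CO3, DMF, rt, argon
Reagents that add atoms: benzyl bromide BrCc1ccccc1
Why: Williamson benzylation of the three phenols only; carbonate does not deprotonate the secondary alcohols, and hydroxide is too poor a leaving group for C4 to ionise at room temperature.

**Step 12**
Reactants: 13 (2R,3R,4R)-7,8-bis(benzyloxy)-2-[4-(benzyloxy)phenyl]chromane-3,4-diol
Product: 14 3,4-O-isopropylidene acetal of 13 (cis-fused dioxolane on the face of ring B)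
Conditions: Me2C(OMe)2, PPTS (cat.), acetone, rt
Reagents that add atoms: 2,2-dimethoxypropane COC(C)(C)OC
Why: Acid-catalysed transketalisation; only a cis-3,4-diol can form the five-membered dioxolane, so the step also serves as a check of the relative configuration.

**Step 13**
Reactants: 15 3,4-bis(benzyloxy)benzaldehyde
Product: 16 ethyl (E)-3-[3,4-bis(benzyloxy)phenyl]acrylate
Conditions: (EtO)2P(O)CH2CO2Et, NaH, THF, 0 °C to rt
Reagents that add atoms: triethyl phosphonoacetate CCOC(=O)CP(=O)(OCC)OCC
Why: Horner–Wadsworth–Emmons olefination gives the E-cinnamate.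

**Step 14**
Reactants: 16 ethyl (E)-3-[3,4-bis(benzyloxy)phenyl]acrylate
Product: 17 (E)-3-[3,4-bis(benzyloxy)phenyl]prop-2-en-1-ol
Conditions: i-Bu2AlH, CH2Cl2, −78 to 0 °C; aq. KNaC4H4O6
Reagents that add atoms: none
Why: 1,2-Reduction of the cinnamate, as in step 4.

**Step 15**
Reactants: 17 (E)-3-[3,4-bis(benzyloxy)phenyl]prop-2-en-1-ol
Product: 18 (E)-3-[3,4-bis(benzyloxy)phenyl]allyl methyl carbonate
Conditions: ClCO2Me, pyridine, CH2Cl2, 0 °C
Reagents that add atoms: methyl chloroformate COC(=O)Cl
Why: Carbonate formation, as in step 5.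

**Step 16**
Reactants: 8 lithium 2,2-di-tert-butyl-5-vinyl-1,3,2-benzodioxasilol-4-olate; 18 (E)-3-[3,4-bis(benzyloxy)phenyl]allyl methyl carbonate
Product: 19 (S)-4-({1-[3,4-bis(benzyloxy)phenyl]prop-2-en-1-yl}oxy)-2,2-di-tert-butyl-5-vinyl-1,3,2-benzodioxasilole
Conditions: [Ir(cod)Cl]2 (2 mol%), (Sa,Sc,Sc)-binaphthol N,N-bis(1-phenylethyl)phosphoramidite (4 mol%, pre-activated with n-PrNH2), THF, rt
Reagents that add atoms: none
Why: The same iridium-catalysed allylic etherification as in step 7, run with a second portion of the stored aryloxide; the ligand sets the upper C2 stereocentre (S).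

**Step 17**
Reactants: 19 (S)-4-({1-[3,4-bis(benzyloxy)phenyl]prop-2-en-1-yl}oxy)-2,2-di-tert-butyl-5-vinyl-1,3,2-benzodioxasilole
Product: 20 (2S)-2-[3,4-bis(benzyloxy)phenyl]-7,8-(di-tert-butylsilylenedioxy)-2H-chromene
Conditions: second-generation Grubbs catalyst (3 mol%), CH2Cl2 (0.01 M), 40 °C
Reagents that add atoms: none
Why: Ring-closing metathesis, as in step 8.

**Step 18**
Reactants: 20 (2S)-2-[3,4-bis(benzyloxy)phenyl]-7,8-(di-tert-butylsilylenedioxy)-2H-chromene
Product: 21 (2S)-2-[3,4-bis(benzyloxy)phenyl]-2H-chromene-7,8-diol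
Conditions: Bu4NF, AcOH, THF, 0 °C, argon; used crude
Reagents that add atoms: none
Why: Fluoride removes the silylene; the benzyl ethers are inert, and with the 4'-oxygen benzylated there is no quinone methide path to racemisation.

**Step 19**
Reactants: 21 (2S)-2-[3,4-bis(benzyloxy)phenyl]-2H-chromene-7,8-diol
Product: 22 (2S)-7,8-bis(benzyloxy)-2-[3,4-bis(benzyloxy)phenyl]-2H-chromene
Conditions: BnBr, K2CO3, DMF, rt, argon
Reagents that add atoms: benzyl bromide BrCc1ccccc1
Why: Williamson benzylation of the catechol; the flavene tolerates mild base.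

**Step 20**
Reactants: 22 (2S)-7,8-bis(benzyloxy)-2-[3,4-bis(benzyloxy)phenyl]-2H-chromene
Product: 23 (2R,3S,4R)-7,8-bis(benzyloxy)-2-[3,4-bis(benzyloxy)phenyl]-3-bromochroman-4-ol (2,3-trans-3,4-trans)
Conditions: NBS, THF/H2O (4:1), 0 °C, dark
Reagents that add atoms: N-bromosuccinimide O=C1CCC(=O)N1Br; water O
Why: Bromohydrin formation, a known reaction of 2H-chromenes: electrophilic bromine attacks C3 of the electron-rich styrene-type double bond on the face away from ring B, and water captures the benzylic C4 cation anti to bromine. Bromine thus ends trans and the C4 hydroxyl cis to ring B.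

**Step 21**
Reactants: 23 (2R,3S,4R)-7,8-bis(benzyloxy)-2-[3,4-bis(benzyloxy)phenyl]-3-bromochroman-4-ol
Product: 25 (2R,3S,4S)-4-(benzylsulfanyl)-7,8-bis(benzyloxy)-2-[3,4-bis(benzyloxy)phenyl]chroman-3-ol (2,3-cis-3,4-trans), via syn-epoxide 24 (not isolated)
Conditions: BnSH, Cs2CO3, DMF, 0 °C to rt
Reagents that add atoms: phenylmethanethiol SCc1ccccc1
Why: Intramolecular Williamson displacement of bromide by the C4 alkoxide inverts C3 and puts the epoxide oxygen on the face of ring B. The thiolate then opens the epoxide at the benzylic C4 with inversion, which leaves C3–OH cis to ring B and the sulfur trans to it.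

**Step 22**
Reactants: 14 3,4-O-isopropylidene acetal of 13; 25 (2R,3S,4S)-4-(benzylsulfanyl)-7,8-bis(benzyloxy)-2-[3,4-bis(benzyloxy)phenyl]chroman-3-ol
Product: 26 heptabenzyl ether 3,4-acetonide of 28 (upper 3-OH free; configuration as in 28)
Conditions: AgBF4, 2,6-di-tert-butyl-4-methylpyridine, 4 Å MS, THF, 0 °C, dark; 14 in threefold excess
Reagents that add atoms: none
Why: Thiophilic activation: monovalent silver removes the benzylthio group as AgSCH2Ph, and the 4-flavanyl cation, stabilised by O1 and the 7-benzyloxy group, alkylates C6 of 14 in a Friedel–Crafts reaction (C6 is ortho to O7 and para to O1; C5 has one activating oxygen and is shielded by the acetonide). Attack comes trans to the C3 hydroxyl and the C2 aryl group of the cation, which sets the upper C4; the hindered pyridine traps HBF4 so that the benzylic acetonide survives.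

**Step 23**
Reactants: 26 heptabenzyl ether 3,4-acetonide of 28
Product: 27 heptabenzyl ether of 28 (all seven phenols benzylated; three secondary hydroxyls free)
Conditions: AcOH/H2O/THF (3:1:1), 40 °C
Reagents that add atoms: none
Why: Mild acetal hydrolysis through the dimethyl-substituted oxocarbenium ion, which forms more easily than the C4 benzylic cation, so C4 should keep its configuration.

**Step 24**
Reactants: 27 heptabenzyl ether of 28
Product: 28 (2R,3R,4R)-6-[(2R,3R,4S)-2-(3,4-dihydroxyphenyl)-3,7,8-trihydroxychroman-4-yl]-2-(4-hydroxyphenyl)chromane-3,4,7,8-tetrol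
Conditions: H2 (1 atm), Pd(OH)2/C, THF/MeOH (1:1), rt; filtration under argon
Reagents that add atoms: none
Why: Hydrogenolysis of the seven benzyl ethers under neutral conditions; the secondary benzylic C4 hydroxyl and the C2–O1 bonds are cleaved far more slowly than O-benzyl groups.

## Compound list

1 | 2,3,4-trihydroxybenzaldehyde | O=Cc1ccc(O)c(O)c1O | starting material
2 | 2,2-di-tert-butyl-4-hydroxy-1,3,2-benzodioxasilole-5-carbaldehyde | O=Cc1ccc2O[Si](C(C)(C)C)(C(C)(C)C)Oc2c1O | intermediate
3 | 2,2-di-tert-butyl-5-vinyl-1,3,2-benzodioxasilol-4-ol | C=Cc1ccc2O[Si](C(C)(C)C)(C(C)(C)C)Oc2c1O | intermediate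
4 | methyl (E)-4-hydroxycinnamate | COC(=O)/C=C/c1ccc(O)cc1 | starting material
5 | methyl (E)-3-[4-(triisopropylsilyloxy)phenyl]acrylate | COC(=O)/C=C/c1ccc(O[Si](C(C)C)(C(C)C)C(C)C)cc1 | intermediate
6 | (E)-3-[4-(triisopropylsilyloxy)phenyl]prop-2-en-1-ol | OC/C=C/c1ccc(O[Si](C(C)C)(C(C)C)C(C)C)cc1 | intermediate
7 | (E)-3-[4-(triisopropylsilyloxy)phenyl]allyl methyl carbonate | COC(=O)OC/C=C/c1ccc(O[Si](C(C)C)(C(C)C)C(C)C)cc1 | intermediate
8 | lithium 2,2-di-tert-butyl-5-vinyl-1,3,2-benzodioxasilol-4-olate | [Li+].[O-]c1c(C=C)ccc2O[Si](C(C)(C)C)(C(C)(C)C)Oc12 | intermediate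
9 | (S)-2,2-di-tert-butyl-4-({1-[4-(triisopropylsilyloxy)phenyl]prop-2-en-1-yl}oxy)-5-vinyl-1,3,2-benzodioxasilole | C=C[C@H](Oc1c(C=C)ccc2O[Si](C(C)(C)C)(C(C)(C)C)Oc12)c1ccc(O[Si](C(C)C)(C(C)C)C(C)C)cc1 | intermediate
10 | (2S)-7,8-(di-tert-butylsilylenedioxy)-2-[4-(triisopropylsilyloxy)phenyl]-2H-chromene | CC(C)[Si](Oc1ccc([C@H]2Oc3c(ccc4O[Si](C(C)(C)C)(C(C)(C)C)Oc34)C=C2)cc1)(C(C)C)C(C)C | intermediate
11 | (2S)-2-(4-hydroxyphenyl)-2H-chromene-7,8-diol | Oc1ccc([C@H]2Oc3c(ccc(O)c3O)C=C2)cc1 | intermediate
12 | (2R,3R,4R)-2-(4-hydroxyphenyl)chromane-3,4,7,8-tetrol | Oc1ccc([C@H]2Oc3c(ccc(O)c3O)[C@@H](O)[C@H]2O)cc1 | intermediate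
13 | (2R,3R,4R)-7,8-bis(benzyloxy)-2-[4-(benzyloxy)phenyl]chromane-3,4-diol | c1ccccc1COc1ccc([C@H]2Oc3c(ccc(OCc4ccccc4)c3OCc3ccccc3)[C@@H](O)[C@H]2O)cc1 | intermediate
14 | 3,4-O-isopropylidene acetal of 13 (all-cis) | c1ccccc1COc1ccc([C@H]2Oc3c(ccc(OCc4ccccc4)c3OCc3ccccc3)[C@@H](OC(C)(C)O5)[C@H]25)cc1 | intermediate
15 | 3,4-bis(benzyloxy)benzaldehyde | O=Cc1ccc(OCc2ccccc2)c(OCc2ccccc2)c1 | starting material
16 | ethyl (E)-3-[3,4-bis(benzyloxy)phenyl]acrylate | CCOC(=O)/C=C/c1ccc(OCc2ccccc2)c(OCc2ccccc2)c1 | intermediate
17 | (E)-3-[3,4-bis(benzyloxy)phenyl]prop-2-en-1-ol | OC/C=C/c1ccc(OCc2ccccc2)c(OCc2ccccc2)c1 | intermediate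
18 | (E)-3-[3,4-bis(benzyloxy)phenyl]allyl methyl carbonate | COC(=O)OC/C=C/c1ccc(OCc2ccccc2)c(OCc2ccccc2)c1 | intermediate
19 | (S)-4-({1-[3,4-bis(benzyloxy)phenyl]prop-2-en-1-yl}oxy)-2,2-di-tert-butyl-5-vinyl-1,3,2-benzodioxasilole | C=C[C@H](Oc1c(C=C)ccc2O[Si](C(C)(C)C)(C(C)(C)C)Oc12)c1ccc(OCc2ccccc2)c(OCc2ccccc2)c1 | intermediate
20 | (2S)-2-[3,4-bis(benzyloxy)phenyl]-7,8-(di-tert-butylsilylenedioxy)-2H-chromene | c1ccccc1COc1ccc([C@H]2Oc3c(ccc4O[Si](C(C)(C)C)(C(C)(C)C)Oc34)C=C2)cc1OCc1ccccc1 | intermediate
21 | (2S)-2-[3,4-bis(benzyloxy)phenyl]-2H-chromene-7,8-diol | c1ccccc1COc1ccc([C@H]2Oc3c(ccc(O)c3O)C=C2)cc1OCc1ccccc1 | intermediate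
22 | (2S)-7,8-bis(benzyloxy)-2-[3,4-bis(benzyloxy)phenyl]-2H-chromene | c1ccccc1COc1ccc([C@H]2Oc3c(ccc(OCc4ccccc4)c3OCc3ccccc3)C=C2)cc1OCc1ccccc1 | intermediate
23 | (2R,3S,4R)-7,8-bis(benzyloxy)-2-[3,4-bis(benzyloxy)phenyl]-3-bromochroman-4-ol | c1ccccc1COc1ccc([C@H]2Oc3c(ccc(OCc4ccccc4)c3OCc3ccccc3)[C@@H](O)[C@@H]2Br)cc1OCc1ccccc1 | intermediate
24 | (2R,3R,4R)-7,8-bis(benzyloxy)-2-[3,4-bis(benzyloxy)phenyl]-3,4-epoxychromane (epoxide oxygen cis to ring B) | c1ccccc1COc1ccc([C@H]2Oc3c(ccc(OCc4ccccc4)c3OCc3ccccc3)[C@H]5O[C@@H]25)cc1OCc1ccccc1 | intermediate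
25 | (2R,3S,4S)-4-(benzylsulfanyl)-7,8-bis(benzyloxy)-2-[3,4-bis(benzyloxy)phenyl]chroman-3-ol | c1ccccc1COc1ccc([C@H]2Oc3c(ccc(OCc4ccccc4)c3OCc3ccccc3)[C@H](SCc5ccccc5)[C@H]2O)cc1OCc1ccccc1 | intermediate
26 | heptabenzyl ether 3,4-acetonide of 28 (upper 3-OH free) | c1ccccc1COc1ccc([C@H]2Oc3c(cc([C@H]4c5ccc(OCc6ccccc6)c(OCc6ccccc6)c5O[C@H](c5ccc(OCc6ccccc6)c(OCc6ccccc6)c5)[C@@H]4O)c(OCc4ccccc4)c3OCc3ccccc3)[C@@H](OC(C)(C)O7)[C@H]27)cc1 | intermediate
27 | heptabenzyl ether of 28 | c1ccccc1COc1ccc([C@H]2Oc3c(cc([C@H]4c5ccc(OCc6ccccc6)c(OCc6ccccc6)c5O[C@H](c5ccc(OCc6ccccc6)c(OCc6ccccc6)c5)[C@@H]4O)c(OCc4ccccc4)c3OCc3ccccc3)[C@@H](O)[C@H]2O)cc1 | intermediate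
28 | (2R,3R,4R)-6-[(2R,3R,4S)-2-(3,4-dihydroxyphenyl)-3,7,8-trihydroxychroman-4-yl]-2-(4-hydroxyphenyl)chromane-3,4,7,8-tetrol | Oc1ccc([C@H]2Oc3c(cc([C@H]4c5ccc(O)c(O)c5O[C@H](c5ccc(O)c(O)c5)[C@@H]4O)c(O)c3O)[C@@H](O)[C@H]2O)cc1 | target

## Step count and least certain steps

Total: 24 steps. Longest linear sequence: 12 steps (from 1 through steps 1, 2, 6–12 and 22–24; the lines from 4 through steps 3–5, 7–12 and 22–24 and from 15 through steps 13–24 are equally long).

**Step 10 (key step).** The enzyme may hold 11 with the wrong face toward the iron, dioxygenate ring B or ring A, or hydroxylate C2. The catechol may chelate the active-site iron and shut the enzyme down. Compound 11 may racemise in buffer by reversible opening of the C2–O1 bond, or oxidise at the catechol. The fallback uses known chemistry, sets out from 11 and returns at 13. Benzylation of 11 (BnBr, K2CO3, DMF) would give (2S)-7,8-bis(benzyloxy)-2-[4-(benzyloxy)phenyl]-2H-chromene F1. A Woodward cis-hydroxylation of F1 (I2, AgOAc, AcOH) would first give the 2,3-trans-3,4-trans 3-iodo-4-acetate F2, with iodine on the face away from ring B. In wet AcOH the neighbouring acetate would displace iodide from the rear through an acetoxonium ion, whose hydrolysis would give the all-cis hydroxy acetates, namely the 3-acetate F3 and the 4-acetate F4. Methanolysis of either (K2CO3, MeOH) would give 13.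

**Step 7.** The crowded aryloxide may react slowly, and the electron-rich branched ether may re-ionise on the catalyst, so that the branched product is partly lost to the linear isomer and its enantiomeric purity erodes. What is learnt here carries over to step 16. The fallback sets out from 2 and 6 and returns at 10. Oxidation of 6 with MnO2 would give (E)-3-[4-(triisopropylsilyloxy)phenyl]acrylaldehyde F5. An oxa-Michael/aldol condensation of 2 with F5, catalysed by a diarylprolinol silyl ether, would give (2R)-7,8-(di-tert-butylsilylenedioxy)-2-[4-(triisopropylsilyloxy)phenyl]-2H-chromene-3-carbaldehyde F6. Decarbonylation of F6 with one equivalent of RhCl(PPh3)3 in toluene at 80 °C would give 10, the rhodium ending as RhCl(CO)(PPh3)2.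

**Step 20.** Bromine may be delivered with poor facial selectivity, or may substitute the electron-rich rings; the syn-epoxide of step 21 may solvolyse before the thiolate reaches it. The fallback sets out from 22 and returns at 26. Hydroboration–oxidation (BH3·THF; H2O2, NaOH) would give the 2,3-trans alcohol (2R,3S)-7,8-bis(benzyloxy)-2-[3,4-bis(benzyloxy)phenyl]chroman-3-ol F7. Dess–Martin oxidation would give the flavan-3-one F8. Reduction with LiB(s-Bu)3H from the face away from ring B would give the 2,3-cis alcohol (2R,3R)-7,8-bis(benzyloxy)-2-[3,4-bis(benzyloxy)phenyl]chroman-3-ol F9. DDQ with 2-ethoxyethanol in CH2Cl2 would give the 3,4-trans 4-(2-ethoxyethoxy) ether F10. Coupling of F10 with 14 under BF3·OEt2 in CH2Cl2 at −78 °C would give 26.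

**Step 22.** The benzylated ring A of 14 may be too weak a nucleophile, so the cation may be consumed by self-condensation of 25 or by loss of the C3 proton; released acid may open the acetonide. The fallback sets out from 12 and 25 and returns at 28. The free phenol 12, a much stronger nucleophile at C6, would be coupled with 25 under AgBF4 in THF at 0 °C to give the upper-unit tetrabenzyl ether of 28 F11. Hydrogenolysis of F11 over Pd(OH)2/C would give 28.

**Step 24.** Hydrogen may also cleave the benzylic C4–OH bond of the lower unit, debenzylation of seven ethers may stall, and the product may oxidise during isolation. The fallback sets out from 26 and returns at 28. Hydrogenolysis would be run with the acetonide still in place, giving the 3,4-acetonide of 28 F12, in which C4–O is held in the acetal. Hydrolysis with dilute aqueous AcOH under argon would give 28.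

## Further compounds

F1 | step 10 | (2S)-7,8-bis(benzyloxy)-2-[4-(benzyloxy)phenyl]-2H-chromene | c1ccccc1COc1ccc([C@H]2Oc3c(ccc(OCc4ccccc4)c3OCc3ccccc3)C=C2)cc1
F2 | step 10 | 2,3-trans-3,4-trans 7,8-bis(benzyloxy)-2-[4-(benzyloxy)phenyl]-3-iodochroman-4-yl acetate | c1ccccc1COc1ccc([C@H]2Oc3c(ccc(OCc4ccccc4)c3OCc3ccccc3)[C@@H](OC(C)=O)[C@@H]2I)cc1
F3 | step 10 | all-cis 7,8-bis(benzyloxy)-2-[4-(benzyloxy)phenyl]-4-hydroxychroman-3-yl acetate | c1ccccc1COc1ccc([C@H]2Oc3c(ccc(OCc4ccccc4)c3OCc3ccccc3)[C@@H](O)[C@H]2OC(C)=O)cc1
F4 | step 10 | all-cis 7,8-bis(benzyloxy)-2-[4-(benzyloxy)phenyl]-3-hydroxychroman-4-yl acetate | c1ccccc1COc1ccc([C@H]2Oc3c(ccc(OCc4ccccc4)c3OCc3ccccc3)[C@@H](OC(C)=O)[C@H]2O)cc1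
F5 | step 7 | (E)-3-[4-(triisopropylsilyloxy)phenyl]acrylaldehyde | O=C/C=C/c1ccc(O[Si](C(C)C)(C(C)C)C(C)C)cc1
F6 | step 7 | (2R)-7,8-(di-tert-butylsilylenedioxy)-2-[4-(triisopropylsilyloxy)phenyl]-2H-chromene-3-carbaldehyde | CC(C)[Si](Oc1ccc([C@H]2Oc3c(ccc4O[Si](C(C)(C)C)(C(C)(C)C)Oc34)C=C2C=O)cc1)(C(C)C)C(C)C
F7 | step 20 | (2R,3S)-7,8-bis(benzyloxy)-2-[3,4-bis(benzyloxy)phenyl]chroman-3-ol | c1ccccc1COc1ccc([C@H]2Oc3c(ccc(OCc4ccccc4)c3OCc3ccccc3)C[C@@H]2O)cc1OCc1ccccc1
F8 | step 20 | (2R)-7,8-bis(benzyloxy)-2-[3,4-bis(benzyloxy)phenyl]chroman-3-one | c1ccccc1COc1ccc([C@H]2Oc3c(ccc(OCc4ccccc4)c3OCc3ccccc3)CC2=O)cc1OCc1ccccc1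
F9 | step 20 | (2R,3R)-7,8-bis(benzyloxy)-2-[3,4-bis(benzyloxy)phenyl]chroman-3-ol | c1ccccc1COc1ccc([C@H]2Oc3c(ccc(OCc4ccccc4)c3OCc3ccccc3)C[C@H]2O)cc1OCc1ccccc1
F10 | step 20 | (2R,3R,4S)-7,8-bis(benzyloxy)-2-[3,4-bis(benzyloxy)phenyl]-4-(2-ethoxyethoxy)chroman-3-ol | c1ccccc1COc1ccc([C@H]2Oc3c(ccc(OCc4ccccc4)c3OCc3ccccc3)[C@H](OCCOCC)[C@H]2O)cc1OCc1ccccc1
F11 | step 22 | 3',4',7,8-tetra-O-benzyl ether of 28 on the upper unit (lower unit free) | Oc1ccc([C@H]2Oc3c(cc([C@H]4c5ccc(OCc6ccccc6)c(OCc6ccccc6)c5O[C@H](c5ccc(OCc6ccccc6)c(OCc6ccccc6)c5)[C@@H]4O)c(O)c3O)[C@@H](O)[C@H]2O)cc1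
F12 | step 24 | 3,4-O-isopropylidene acetal of 28 (lower unit) | Oc1ccc([C@H]2Oc3c(cc([C@H]4c5ccc(O)c(O)c5O[C@H](c5ccc(O)c(O)c5)[C@@H]4O)c(O)c3O)[C@@H](OC(C)(C)O7)[C@H]27)cc1
A1 | alternative 1 | octabenzyl ether 3,4-acetonide of the target | c9ccccc9COc1ccc([C@H]2Oc3c(cc([C@H]4c5ccc(OCc9ccccc9)c(OCc9ccccc9)c5O[C@H](c5ccc(OCc9ccccc9)c(OCc9ccccc9)c5)[C@@H]4OCc9ccccc9)c(OCc9ccccc9)c3OCc9ccccc9)[C@@H](OC(C)(C)O8)[C@H]28)cc1
A2 | alternative 2 | all-cis 4-allyloxy-3-(benzyldimethylsilyl)-4',7,8-tris(benzyloxy)flavan | c9ccccc9COc1ccc([C@H]2Oc3c(ccc(OCc9ccccc9)c3OCc9ccccc9)[C@@H](OCC=C)[C@H]2[Si](C)(C)Cc9ccccc9)cc1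
A3 | alternative 2 | 3,4-bis(benzyloxy)-2-hydroxybenzaldehyde diallyl acetal | C=CCOC(OCC=C)c1ccc(OCc2ccccc2)c(OCc2ccccc2)c1O
A4 | alternative 2 | (Z)-benzyldimethyl[2-(4-benzyloxyphenyl)vinyl]silane | C[Si](C)(Cc1ccccc1)/C=C\c1ccc(OCc2ccccc2)cc1
A5 | alternative 3 | all-cis 3,4',7,8-tetrakis(benzyloxy)flavan-4-ol | c9ccccc9COc1ccc([C@H]2Oc3c(ccc(OCc9ccccc9)c3OCc9ccccc9)[C@@H](O)[C@H]2OCc9ccccc9)cc1
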